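Atom and ring labels used throughout: the tetrahydrophthalide half is numbered C1 (lactone C=O), O2, C3, C3a, C4, C5, C6, C7, C7a. The phthalide half carries primed locants (C1' carbonyl, O2', spiro C3'), and C8' is the propyl-bearing carbon. Ring A = butenolide (C1, O2, C3, C3a, C7a); ring B = carbocycle (C3a, C4, C5, C6, C7, C7a); ring C = cyclobutane (C6, C7, C3', C8'); ring D = phthalide lactone with its benzo ring. Compound numbers are those of the steps and the compound list.

## Analysis of the target

Target 22 is the (6S,7R,3'R,8'R) isomer of a bis-lactone built around a cyclobutane. Butenolide ring A carries a (Z)-butylidene group at C3 and shares the C3a=C7a alkene with ring B; ring B is cis-fused through C6–C7 to ring C; and C3' of ring C is the spiro carbon of a phthalide (ring D). All four stereocentres are contiguous and lie on ring C. H-6, H-7, H-8' and the aryl carbon are on one face of ring C (the convex face of the bicyclo[4.2.0] unit). C5, C7a, the propyl group and O2' are on the other, so the propyl group is endo (cis to C5) and O2' is cis to C7a. The sensitive parts are the (Z)-alkylidene butenolide (an enol ester and a diene at once, labile to base, nucleophiles, oxidants and E/Z isomerisation), the allylic C7–H, and the tertiary benzylic C3'–O2' bond on a strained ring, which can ionise under acid. The difficulty lies in a fully substituted cyclobutane with a quaternary spiro centre, in an endo propyl group that is the less stable epimer, and in the need for absolute control although no stereocentre lies outside ring C. The strategy rests on ring B: it shares C6–C7 with the four-membered ring and C3a/C7a with ring A, and with its alkene placed at C3a=C4 it is the cyclohexene of a Diels–Alder reaction between the diene C7a=C3a–C4=C5 of a 4-vinylbutenolide and the C6=C7 alkene of cyclobutenone, whose carbonyl carbon is C3'. That carbonyl then serves twice, as the handle for the propyl group at C8' and as the electrophile for the aryl group at C3', both set by approach to the convex face.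

## Retrosynthetic reasoning

The exocyclic C3=C bond of 22 is cut first. The dienyl enol lactone tolerates neither organometallic reagents nor hydrogenation, so it has to come last. Dehydration of carbinol 20 (through mesylate 21) leads back to a vinylogous aldol between butanal 19 and silyloxyfuran 18, the aromatic enol silane of butenolide 17. The forward reaction must bond only at C3, which is secured because the α-carbon C7a is fully substituted, and must eliminate to the Z alkene, which is favoured because the ring methylene C4 on C3a pushes the propyl chain towards O2.

In 17 the spiro centre is disconnected at the C3'–aryl bond and at the acyl–O2' bond of ring D. This leads to cyclobutanone 13 and the arylmagnesium 15 made from methyl 2-iodobenzoate 14; alkoxide 16 closes ring D on the neighbouring ester. The cut is made here because both α-substituents of the ketone in 13 (C7a on C7, propyl on C8') lie on the concave face. A carbon nucleophile can then only arrive from the convex face, which places the aryl group cis to H-7 and H-8' and the oxygen on the concave face, as in 22. Attack of an oxygen nucleophile on a C3' cation would give the epimer.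

The propyl group at C8' of 13 is traced to the exocyclic alkene of enone 12 and, through dehydration of aldol 10 (mesylate 11), to propanal 8 and the C8' methylene of keto-lactone 7. Direct alkylation of an enolate would bring the chain in from the convex face and give the exo epimer. An sp2 carbon at C8' followed by hydrogen delivery from the convex face puts the chain on the concave face instead. The forward sequence has to enolise the ketone beside a lactone with an activated α-hydrogen, hence boron enolate 9. The base used for the dehydration is allowed to move the ring alkene from C3a=C4 into conjugation at C3a=C7a, which removes the C7a stereocentre.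

Keto-lactone 7 contains rings A, B and C. Cutting C5–C6 and C7–C7a opens ring B into cyclobutenone 3 and vinylbutenolide 6. This is the strategic cut: the four-membered ring is taken from a small strained enone and not built, two C–C bonds are made, the cis ring fusion follows from suprafacial addition, and the absolute configuration of C6 and C7 is left to a chiral boron Lewis acid bound to the only ketone present. The forward reaction needs the regiochemistry in which the unsubstituted diene terminus C5 meets the β-carbon C6, and one enantiotopic face of 3.

Both partners are two steps from commercial compounds. 3 arises by dehydrobromination of bromoketone 2, itself from bromodecarboxylation of keto acid 1. 6 arises by vinyl cross-coupling of bromobutenolide 5, made from tetronic acid 4 by exchange of the enol hydroxyl for bromide.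

## Alternatives that were turned down

Alternative 1: ring contraction of a pyrrolidine by nitrogen deletion.
- Disconnection: the C6–C7 bond of ring C is cut and a nitrogen atom is placed between the two carbons, so ring C becomes the N–H pyrrolidine A2. A2 is in turn the (3+2) adduct of an azomethine ylide (C6–N–C7, from a glycinate imine) with (Z)-3-butylidenephthalide A3 as dipolarophile (C3'=C8').
- Forward key step: N-amination of A2 by a hypervalent iodine oxidant and an ammonia source gives the isodiazene, which expels N2; the C6/C7 biradical recombines to cyclobutane A1.
- For: the contraction is stereospecific when recombination outruns bond rotation, the cis relation of propyl and O2' is inherited from the Z alkene of A3, one cycloaddition fixes all four ring C stereocentres, and asymmetric azomethine ylide cycloadditions are well developed.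
- Against: A3 is an electron-rich enol ester and styrene, not the acceptor alkene that a stabilised ylide needs, and the ylide carbon C7 would have to bond to the fully substituted, oxygen-bearing C3'. In the deletion step only C7 carries a radical-stabilising group (the ester); C6 is a plain secondary radical, so β-scission of the 1,4-biradical into two alkenes competes with closure to a fully substituted four-membered ring. A1 still lacks rings A and B and carbon C1: a Claisen closure of the chain ketone onto the ester, carbonylation at C7a and enol lactonisation would follow, on a base-sensitive spiro-lactone.
- Comparison: on stereochemical economy for ring C this route is stronger. The chosen strategy offers in its place a four-membered ring that arrives intact, one cycloaddition that delivers rings A, B and C with every ring carbon in place, and two remaining stereocentres set by simple convex-face approach.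

Alternative 2: thermal 8π–6π electrocyclisation cascade.
- Disconnection: C8'–C3' and C6–C7 are cut together, so rings B and C unravel into linear tetraene A5 (C8'=C6 E, C5=C4 Z, the butenolide alkene C3a=C7a, and C7=C3' as a Z-ylidenephthalide).
- Forward key step: heating A5 should cause conrotatory 8π closure (C8'–C3') and then disrotatory 6π closure of the cyclooctatriene (C6–C7) to give A4, the 4,5-didehydro derivative of 22. The C4=C5 alkene would then have to be reduced selectively.
- For: no reagent is needed, orbital symmetry converts alkene geometry into the trans relation of propyl and aryl and into the cis ring fusion, and two rings and four stereocentres form in one operation.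
- Against: the C3' terminus is fully substituted, so O2' must turn inward in the helical transition state, which retards the 8π step. The sense of the 6π closure relative to the C8'/C3' substituents is not fixed by symmetry, so two diastereomers are possible. A5 is achiral, so A4 is racemic and the single enantiomer would need a resolution. A5 holds two enol-lactone dienes and three stereodefined alkenes and is delicate to assemble. The last reduction must pick C4=C5 out of a cross-conjugated polyene lactone.
- Comparison: in ring-forming economy this route is stronger. The chosen strategy offers absolute control by a catalyst, robust intermediates, and the fragile butylidene diene only in the final step.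

Alternative 3: cyclopropylcarbinyl ring expansion with carboxylate capture.
- Disconnection: the C6–C8' and C3'–O2' bonds are cut; ring C contracts to a cyclopropane (C3', C6, C7) that carries at C3' the 2-carboxyphenyl group and the C8' carbinol (A7).
- Forward key step: the C8' alcohol of A7 is sulfonylated in a buffered fluorinated alcohol; ionisation is assisted by the C3'–C6 bond, C6 shifts to C8', and the tertiary benzylic cyclobutyl cation at C3' is trapped by the carboxyl group to give spiro keto-lactone A6.
- For: rings C and D form in one step, the migrating carbon keeps its configuration while C8' is inverted, and the cyclopropane can be made by established asymmetric carbene transfer. On absolute stereocontrol this is at least as secure as a cycloaddition with an electron-poor diene.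
- Against: the cation at C3' is planar, and the tethered oxygen would add to the open convex face, anti to C7a and propyl. That gives the C3' epimer of A6, whereas 22 has the oxygen on the concave face. The cyclopropylcarbinyl/cyclobutyl/homoallyl manifold also allows ring-opened products and migration of C7. A6 still lacks ring A: C1, C3 and the butylidene would need acylation at C3a, enol triflate formation, carbonylation and enol lactonisation.
- Comparison: the chosen strategy reverses the roles at C3' (carbon nucleophile onto a ketone), so the large group takes the open face and the oxygen ends where the target has it; it also avoids cationic equilibria on ring C and carries ring A from the start.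

Key step: step 5

Assumption: the (S)-configured catalyst of step 5 is taken to expose the face of 3 that leads to (6S,7R)-7; the sense is to be confirmed on the first run, and the equally available (R)-catalyst is substituted if it is opposite.

## Route

Step 1
Reactants: 1 3-oxocyclobutane-1-carboxylic acid
Product: 2 3-bromocyclobutan-1-one
Conditions: HgO, Br2, MgSO4, CH2Cl2, reflux
Reagents that add atoms: bromine, BrBr
Why: Hunsdiecker-type bromodecarboxylation (Cristol–Firth variant): the mercury carboxylate gives the acyl hypobromite, which loses CO2 in a radical chain, and the cyclobutyl radical takes up bromine; the ketone is untouched and no stereocentre is formed.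

Step 2
Reactants: 2 3-bromocyclobutan-1-one
Product: 3 cyclobut-2-en-1-one
Conditions: Bu3N, neat, rt, product distilled under reduced pressure into a cold trap
Reagents that add atoms: none
Why: E1cB dehydrobromination of a β-bromo ketone; the high-boiling amine and its salt stay behind, so the volatile, easily oligomerised enone is collected clean and used at once as a cold solution.

Step 3
Reactants: 4 tetronic acid
Product: 5 4-bromofuran-2(5H)-one
Conditions: (COBr)2, DMF (cat.), CH2Cl2, 0 °C to rt
Reagents that add atoms: oxalyl bromide, O=C(Br)C(=O)Br
Why: Vilsmeier-type activation of the vinylogous acid: the enol oxygen is turned into a leaving group by the bromoiminium salt and replaced by bromide through addition–elimination at C4.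

Step 4
Reactants: 5 4-bromofuran-2(5H)-one
Product: 6 4-vinylfuran-2(5H)-one
Conditions: Bu3SnCH=CH2, Pd(PPh3)4, BHT (cat.), toluene, 80 °C
Reagents that add atoms: tributyl(vinyl)stannane, C=C[Sn](CCCC)(CCCC)CCCC
Why: Stille cross-coupling; the β-bromo enoate undergoes oxidative addition readily, the base-free conditions spare the lactone, and the radical inhibitor keeps the vinyl butenolide from polymerising.

Step 5
Reactants: 3 cyclobut-2-en-1-one (excess), 6 4-vinylfuran-2(5H)-one
Product: 7 (6S,7R,7aR) endo Diels–Alder adduct: 5,6,7,7a-tetrahydroisobenzofuran-1(3H)-one with the alkene at C3a=C4 and a cyclobutanone cis-fused at C6–C7 (ring C: C6–C7–C3'(=O)–C8'H2, ketone carbon on C7), H-6, H-7 and H-7a all cis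
Conditions: (S)-3,3-diphenyl-1-(o-tolyl)tetrahydro-1H,3H-pyrrolo[1,2-c][1,3,2]oxazaborole (20 mol %), Tf2NH (18 mol %), CH2Cl2, −78 to −40 °C
Reagents that add atoms: none
Why: Protonation of the oxazaborolidine nitrogen by Tf2NH makes boron a strong chiral Lewis acid that binds the ketone of 3 and lowers its LUMO, and the s-cis diene C5=C4–C3a=C7a of 6 then adds across C6=C7 in a concerted, asynchronous (4+2) cycloaddition; the closest known reaction type is the oxazaborolidinium-catalysed enantioselective Diels–Alder reaction of cyclic enones, together with the known use of cyclobutenone as a strain-activated dienophile. Ring B is closed by this intermolecular suprafacial–suprafacial cycloaddition, which forms C5–C6 and C7–C7a and leaves the new alkene at C3a=C4. The step needs one regiochemistry: the β-carbon C6 of the bound enone has the larger LUMO coefficient and pairs with the unsubstituted terminus C5, which has the larger HOMO coefficient in a diene whose acceptor sits on the other terminus, so C7a bonds to the α-carbon C7. C6 and C7 become cis because both bonds form on one face of a cis ring alkene, and their absolute configuration is set by the catalyst, whose aryl groups shield one face of the bound enone. C7a is set by the endo transition state (ring C carbonyl under the diene) but is erased in step 7, so only regio- and enantioface selectivity matter. The ring strain of 3 compensates for the low HOMO of the acceptor-substituted diene, and 3 is used in excess because it oligomerises.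

Step 6
Reactants: 7 Diels–Alder adduct, 8 propanal
Product: 10 8'-(1-hydroxypropyl) derivative of 7 (mixture at C8' and the carbinol carbon; C6, C7 and C7a as in 7), via dibutylboron enolate 9 (not isolated)
Conditions: Bu2BOTf, iPr2NEt, CH2Cl2, −78 °C; 8, −78 to −20 °C; pH 7 buffer, MeOH
Reagents that add atoms: none
Why: Ketone-selective soft enolisation and boron aldol addition: Bu2BOTf binds the more Lewis-basic ketone and the hindered amine removes a proton from the accessible C8' methylene, not from the ring-fusion carbon C7, while a lactone is not enolised by this reagent pair at −78 °C; enolate 9 adds to 8 through a closed transition state. Both new stereocentres disappear in step 7, and the work-up is non-oxidative because peroxide would cause Baeyer–Villiger oxidation of the cyclobutanone.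

Step 7
Reactants: 10 aldol adduct
Product: 12 (6R,7R) 8'-[(E)-propylidene] keto-butenolide: 4,5,6,7-tetrahydroisobenzofuran-1(3H)-one (alkene C3a=C7a) cis-fused at C6–C7 to ring C with C3'=O and C8'=CH–CH2CH3 (same spatial arrangement at C6 and C7 as in 7; the C6 descriptor changes through CIP priorities only), via mesylate 11 (not isolated)
Conditions: MsCl, Et3N, CH2Cl2, 0 °C; then DBU, 0 °C to rt
Reagents that add atoms: none
Why: Mesylation and E1cB elimination give the alkylidene ketone; DBU also removes the doubly activated C7a–H and the dienolate is reprotonated at C4, which moves the ring alkene to the tetrasubstituted, conjugated C3a=C7a position and erases the C7a stereocentre. Endocyclic isomers of the enone are disfavoured by cyclobutenone strain, the cis fusion at C7 is the only stable one, and the alkene geometry has no bearing on later stereochemistry.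

Step 8
Reactants: 12 propylidene keto-butenolide
Product: 13 (6S,7R,8'R) 8'-propyl keto-butenolide: as 12 but with C8'–H and the propyl group cis to C5 (endo), H-6, H-7 and H-8' all cis
Conditions: H2 (1 atm), 10% Pd/C, EtOAc, rt
Reagents that add atoms: none
Why: Heterogeneous hydrogenation delivers both hydrogens to the convex face of the cis-fused bicyclo[4.2.0] core (the face of H-6 and H-7), so H-8' is installed cis to H-6 and the propyl chain ends on the concave face. The strained trisubstituted enone alkene should be reduced well before the tetrasubstituted butenolide alkene, and neutral conditions avoid epimerisation of the kinetically formed endo ketone.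

Step 9
Reactants: 13 8'-propyl keto-butenolide, 14 methyl 2-iodobenzoate
Product: 17 (6S,7R,3'R,8'R) spiro bis-lactone: 13 in which C3' is the spiro C3 of an isobenzofuran-1(3H)-one with the aryl carbon cis to H-7 and H-8' and O2' cis to C7a and propyl (C3 still CH2), via arylmagnesium chloride 15 (not isolated), via chloromagnesium alkoxide 16 (not isolated)
Conditions: 14, iPrMgCl·LiCl, THF, −40 °C; then 13, LaCl3·2LiCl, −78 to 0 °C; aq NH4Cl
Reagents that add atoms: none
Why: Iodine–magnesium exchange gives the ester-bearing Grignard reagent 15, stable at low temperature; LaCl3·2LiCl activates the ketone and suppresses enolisation, and the strained cyclobutanone is much more electrophilic than the butenolide. Both α-substituents of the ketone lie on the concave face, so the aryl group enters from the convex face; the alkoxide oxygen of 16 then attacks the neighbouring ester (5-exo-trig acyl substitution) to close ring D and fix C3' as R.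

Step 10
Reactants: 17 spiro bis-lactone
Product: 18 2-(triisopropylsilyloxy)furan of 17 (ring A as furan O2–C3H=C3a–C7a=C1–OSi(iPr)3; four stereocentres as in 17)
Conditions: TIPSOTf, Et3N, CH2Cl2, 0 °C
Reagents that add atoms: triisopropylsilyl trifluoromethanesulfonate, CC(C)[Si](C(C)C)(C(C)C)OS(=O)(=O)C(F)(F)F
Why: Soft enolisation of a butenolide: silylation of the lactone carbonyl and loss of a C3 proton give the aromatic silyloxyfuran, C3–H2 being the only site whose deprotonation leads to aromaticity; the bulky silyl group makes 18 robust enough for an aqueous work-up.

Step 11
Reactants: 18 silyloxyfuran, 19 butanal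
Product: 20 3-(1-hydroxybutyl) derivative of 17 (mixture at C3 and the carbinol carbon)
Conditions: 19, BF3·OEt2, CH2Cl2, −78 °C; aq NaHCO3
Reagents that add atoms: none
Why: Vinylogous Mukaiyama aldol addition: the BF3-activated aldehyde is attacked by the unsubstituted furan carbon C3 (the α-carbon C7a is fully substituted), which restores the C3a=C7a butenolide; the two new stereocentres are removed in step 12, so no diastereocontrol is needed.

Step 12
Reactants: 20 hydroxybutyl butenolide
Product: 22 target, (6S,7R,3'R,8'R)-(Z)-3-butylidene spiro bis-lactone, via mesylate 21 (not isolated)
Conditions: MsCl, Et3N, CH2Cl2, 0 °C; then DBU, 0 °C to rt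
Reagents that add atoms: none
Why: Mesylation and E1cB elimination through the C3 dienolate (C3–H is vinylogously acidic) give the exocyclic alkene; the Z isomer, with the propyl chain syn to O2 and away from C4H2, avoids A(1,3) strain in the elimination and is also the thermodynamic isomer. Ring C and the phthalide offer no acidic or ionisable site under these conditions.

## Compound list

1 | 3-oxocyclobutane-1-carboxylic acid | O=C1CC(C(=O)O)C1 | starting material
2 | 3-bromocyclobutan-1-one | O=C1CC(Br)C1 | intermediate
3 | cyclobut-2-en-1-one | O=C1CC=C1 | intermediate
4 | tetronic acid (furan-2,4(3H,5H)-dione) | O=C1CC(=O)CO1 | starting material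
5 | 4-bromofuran-2(5H)-one | O=C1C=C(Br)CO1 | intermediate
6 | 4-vinylfuran-2(5H)-one | C=CC1=CC(=O)OC1 | intermediate
7 | (6S,7R,7aR) endo Diels–Alder adduct, tricyclic keto-lactone with alkene C3a=C4 | O=C1OCC2=CC[C@H]3CC(=O)[C@H]3[C@@H]12 | intermediate
8 | propanal | CCC=O | starting material
9 | dibutylboron enolate of 7 (C3'=C8') | O=C1OCC2=CC[C@H]3C=C(OB(CCCC)CCCC)[C@H]3[C@@H]12 | intermediate (not isolated)
10 | 8'-(1-hydroxypropyl) derivative of 7, mixture at C8' and carbinol | O=C1OCC2=CC[C@H]3C(C(O)CC)C(=O)[C@H]3[C@@H]12 | intermediate
11 | methanesulfonate of 10 | O=C1OCC2=CC[C@H]3C(C(OS(C)(=O)=O)CC)C(=O)[C@H]3[C@@H]12 | intermediate (not isolated)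
12 | (6R,7R) 8'-[(E)-propylidene] keto-butenolide (alkene C3a=C7a) | O=C1OCC2=C1[C@@H]1C(=O)/C(=C/CC)[C@@H]1CC2 | intermediate
13 | (6S,7R,8'R) 8'-propyl keto-butenolide, propyl cis to C5 | O=C1OCC2=C1[C@@H]1C(=O)[C@H](CCC)[C@@H]1CC2 | intermediate
14 | methyl 2-iodobenzoate | COC(=O)c1ccccc1I | starting material
15 | [2-(methoxycarbonyl)phenyl]magnesium chloride (LiCl complex) | COC(=O)c1ccccc1[Mg]Cl | intermediate (not isolated)
16 | chloromagnesium alkoxide from addition of 15 to C3' of 13 | O=C1OCC2=C1[C@@H]1[C@@](O[Mg]Cl)(c3ccccc3C(=O)OC)[C@H](CCC)[C@@H]1CC2 | intermediate (not isolated)
17 | (6S,7R,3'R,8'R) spiro bis-lactone with C3 as CH2 | O=C1OCC2=C1[C@@H]1[C@]3(OC(=O)c4ccccc43)[C@H](CCC)[C@@H]1CC2 | intermediate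
18 | 2-(triisopropylsilyloxy)furan of 17 | CC(C)[Si](C(C)C)(C(C)C)Oc1occ2c1[C@@H]1[C@]3(OC(=O)c4ccccc43)[C@H](CCC)[C@@H]1CC2 | intermediate
19 | butanal | CCCC=O | starting material
20 | 3-(1-hydroxybutyl) derivative of 17, mixture at C3 and carbinol | O=C1OC(C(O)CCC)C2=C1[C@@H]1[C@]3(OC(=O)c4ccccc43)[C@H](CCC)[C@@H]1CC2 | intermediate
21 | methanesulfonate of 20 | O=C1OC(C(OS(C)(=O)=O)CCC)C2=C1[C@@H]1[C@]3(OC(=O)c4ccccc43)[C@H](CCC)[C@@H]1CC2 | intermediate (not isolated)
22 | target, (6S,7R,3'R,8'R)-(Z)-3-butylidene-8'-propyl spiro bis-lactone | CCC/C=C1\OC(=O)C2=C1CC[C@H]1[C@@H](CCC)[C@@]3(OC(=O)c4ccccc43)[C@@H]21 | target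

## Step count and least certain steps

Total: 12 steps. Longest linear sequence: 10 steps (1 → 2 → 3 → 7 → 10 → 12 → 13 → 17 → 18 → 20 → 22; the branch from 4 through 5 and 6 to 7 is equally long).

Step 5 (key step). The most likely failure is a cycloaddition that is too slow. The diene has a low HOMO, and its lactone carbonyl competes with the enone for the boron Lewis acid, so oligomerisation of 3 may outrun the reaction. A second concern is erosion of regio- or enantioface selectivity, because the alkyl branch at C3a directs opposite to the terminal acceptor. Fallback, setting out from 3 and returning at 7: 3 is treated with Br2 in CH2Cl2 at −78 °C to give trans-2,3-dibromocyclobutan-1-one F1, and Et3N then removes HBr to give 2-bromocyclobut-2-en-1-one F2, a more electrophilic dienophile of the α-halo enone type. Cycloaddition of F2 with 6 under the oxazaborolidine/Tf2NH system of step 5 (catalyst enantiomer chosen afresh for the (6S) adduct) should give the 7-bromo analogue of 7 F3. Zn in AcOH at 0 °C should then remove the bromine through the zinc enolate, whose protonation at C7 can only restore the cis ring fusion, giving 7.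

Step 6. The most likely failure is loss of site selectivity in the enolisation. C7a–H is activated by both the lactone and the alkene, so deprotonation there, or a premature alkene shift that exposes the acidic C3 methylene of a butenolide, would divert the aldehyde or consume the boron reagent. Fallback, setting out from 7 and returning at 12: the lactone is masked before the ketone is enolised. DBU (cat.) in CH2Cl2 should move the alkene into conjugation to give keto-butenolide F4. TIPSOTf (1.05 equiv) and Et3N at −78 °C silylate the most acidic site to give 2-silyloxyfuran ketone F5, in which ring A is aromatic and has no acidic hydrogen. LDA in THF at −78 °C then removes a proton from the accessible C8' methylene, and the lithium enolate adds to 8 to give aldol F6. MsCl/Et3N followed by DBU gives propylidene ketone F7, and HF·pyridine in THF removes the silyl group to return the conjugated butenolide 12.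

Step 9. The most likely failure is proton transfer in place of addition. The ketone is flanked by two α-substituents and the nucleophile is ortho-substituted, so deprotonation at C3 of the butenolide or at the ketone α-carbons may compete; ring opening of the strained tertiary cyclobutanolate before lactonisation is a second concern. Fallback, setting out from 13 and returning at 17: a less basic, ester-free aryl nucleophile is used and ring D is closed separately. N,N-Diethylbenzamide is ortho-lithiated (s-BuLi, TMEDA, THF, −78 °C) and transmetalated with CeCl3 to [2-(diethylcarbamoyl)phenyl]cerium dichloride F9, which should add to 13 from the convex face without enolisation to give hydroxy amide F10. TsOH·H2O in toluene at 80 °C then closes ring D with loss of diethylamine to give 17.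

Step 8. What may go wrong is over-reduction (hydrogenolysis of the allylic C3–O2 bond or slow reduction of the butenolide on palladium), incomplete face discrimination, or epimerisation of the endo ketone at C8' to the more stable exo epimer during handling. Fallback, setting out from 12 and returning at 13: the two hydrogens are delivered in separate events. RhCl(PPh3)3-catalysed 1,4-hydrosilylation with Et3SiH (benzene, 50 °C) should convert the enone into triethylsilyl enol ether F8 (C3'=C8') and leave the tetrasubstituted butenolide alone. Bu4NF buffered with AcOH in THF at −78 °C then releases the enolate, which is protonated kinetically on the convex face to give 13.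

## Further compounds

F1 | step 5 | trans-2,3-dibromocyclobutan-1-one (racemic, one enantiomer drawn) | O=C1C[C@H](Br)[C@H]1Br
F2 | step 5 | 2-bromocyclobut-2-en-1-one | O=C1CC=C1Br
F3 | step 5 | 7-bromo analogue of 7 (Br in place of H-7) | O=C1OCC2=CC[C@H]3CC(=O)[C@@]3(Br)[C@@H]12
F4 | step 6 | conjugated keto-butenolide (alkene C3a=C7a, C8' as CH2) | O=C1OCC2=C1[C@@H]1C(=O)C[C@@H]1CC2
F5 | step 6 | 2-(triisopropylsilyloxy)furan of F4 | CC(C)[Si](C(C)C)(C(C)C)Oc1occ2c1[C@@H]1C(=O)C[C@@H]1CC2
F6 | step 6 | 8'-(1-hydroxypropyl) derivative of F5 (mixture at C8' and carbinol) | CC(C)[Si](C(C)C)(C(C)C)Oc1occ2c1[C@@H]1C(=O)C(C(O)CC)[C@@H]1CC2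
F7 | step 6 | 8'-[(E)-propylidene] derivative of F5 | CC(C)[Si](C(C)C)(C(C)C)Oc1occ2c1[C@@H]1C(=O)/C(=C/CC)[C@@H]1CC2
F8 | step 8 | triethylsilyl enol ether (C3'=C8') of 13 | O=C1OCC2=C1[C@@H]1C(O[Si](CC)(CC)CC)=C(CCC)[C@@H]1CC2
F9 | step 9 | [2-(diethylcarbamoyl)phenyl]cerium dichloride | CCN(CC)C(=O)c1ccccc1[Ce](Cl)Cl
F10 | step 9 | C3' tertiary alcohol carrying a 2-(diethylcarbamoyl)phenyl group (aryl on the convex face) | O=C1OCC2=C1[C@@H]1[C@@](O)(c3ccccc3C(=O)N(CC)CC)[C@H](CCC)[C@@H]1CC2
A1 | alternative 1 | methyl 3'-oxo-3-(4-oxooctyl)-4-propyl-3'H-spiro[cyclobutane-1,1'-isobenzofuran]-2-carboxylate | CCCCC(=O)CCC[C@H]1[C@@H](CCC)[C@@]2(OC(=O)c3ccccc32)[C@H]1C(=O)OC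
A2 | alternative 1 | methyl 3'-oxo-5-(4-oxooctyl)-4-propyl-3'H-spiro[pyrrolidine-3,1'-isobenzofuran]-2-carboxylate | CCCCC(=O)CCC[C@@H]1N[C@H](C(=O)OC)[C@]2(OC(=O)c3ccccc32)[C@@H]1CCC
A3 | alternative 1 | (Z)-3-butylideneisobenzofuran-1(3H)-one | CCC/C=C1\OC(=O)c2ccccc12
A4 | alternative 2 | 4,5-didehydro derivative of 22 (ring B as cyclohexa-1,3-diene) | CCC/C=C1\OC(=O)C2=C1C=C[C@H]1[C@@H](CCC)[C@@]3(OC(=O)c4ccccc43)[C@@H]21
A5 | alternative 2 | linear tetraene: (Z)-5-butylidene-4-[(1Z,3E)-hepta-1,3-dienyl]-3-[(Z)-(3-oxoisobenzofuran-1(3H)-ylidene)methyl]furan-2(5H)-one | CCC/C=C1\OC(=O)C(/C=C2\OC(=O)c3ccccc32)=C1/C=C\C=C\CCC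
A6 | alternative 3 | 7-propyl-3'H-spiro[bicyclo[4.2.0]octane-8,1'-isobenzofuran]-2,3'-dione | O=C1CCC[C@H]2[C@@H](CCC)[C@@]3(OC(=O)c4ccccc43)[C@@H]12
A7 | alternative 3 | 2-[7-(1-hydroxybutyl)-2-oxobicyclo[4.1.0]heptan-7-yl]benzoic acid | O=C1CCC[C@@H]2[C@H]1[C@@]2(c1ccccc1C(=O)O)[C@H](O)CCC
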